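**Plan**

Chain numbering runs from C1' (benzylic) to C15' (gem-dimethyl carbon). The retrosynthesis cuts the C5' acetate, the benzyl–alkenyl bond C1'–C2', C3'–CH3 and C4'–C5', then O–C12' together with C14'–H, and last C12'=C13'.
Enabling feature: in the oxolane ring the oxygen ties the gem-dimethyl carbon C15' to the allylic carbon C12', and the carbinol C14' sits between them. The ring is therefore a reduced β-alkoxy ketone that unravels to an achiral α'-hydroxy dienone (C15'–OH, C14'=O, C12'=C13', C10'=C11').
Forward: geraniol supplies C5'–C12' and 3-hydroxy-3-methylbutan-2-one supplies C13'–C15'. The oxolane, the only ring to be made, closes in step 5. C5' is then raised to the enal, C2'–C4' arrive by propargylation, and methylalumination with benzylic cross-coupling joins the chain to the silylated hydroquinone. Acetylation and one global desilylation finish the synthesis.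
Stereochemistry: C12' and C14' come from a chiral ruthenium hydrogenation catalyst acting on an equilibrating ketone pool, and C5' from a chiral phosphoric acid-catalysed allenylboration. 6'E comes from geraniol, 10'E from the SeO2 oxidation and 2'E from syn-carbometalation.

Key step: step 5

Assumption: the facial sense of the catalysts in steps 5 and 9 is extrapolated from simple ketones (larger flank in the place of the aryl group of acetophenone) and from aryl and alkenyl aldehydes; should a model run show the opposite sense, the antipodal catalyst is used and nothing else changes.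

**Step 1**
Reactants: 1 geraniol
Product: 2 tert-butyl{[(2E)-3,7-dimethylocta-2,6-dien-1-yl]oxy}dimethylsilane
Conditions: TBSCl, imidazole, CH2Cl2, 0 °C to rt
Reagents that add atoms: tert-butyldimethylsilyl chloride CC(C)(C)[Si](C)(C)Cl
Why: Imidazole-promoted silyl ether formation at a primary allylic alcohol gives a group that should withstand the oxidations, the aqueous base of step 4 and the alkoxide of step 5.

**Step 2**
Reactants: 2 geranyl silyl ether
Product: 3 (2E,6E)-8-(tert-butyldimethylsilyloxy)-2,6-dimethylocta-2,6-dien-1-ol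
Conditions: SeO2 (cat.), t-BuOOH, salicylic acid (cat.), CH2Cl2, 0 °C to rt
Reagents that add atoms: tert-butyl hydroperoxide CC(C)(C)OO (oxygen relayed through SeO2)
Why: Catalytic SeO2 allylic oxidation (ene reaction, then [2,3]-sigmatropic shift) attacks the more electron-rich terminal alkene at its E-methyl group, which fixes the 10'E geometry, and any enal 4 from over-oxidation is simply carried into step 3.

**Step 3**
Reactants: 3 allylic alcohol
Product: 4 (2E,6E)-8-(tert-butyldimethylsilyloxy)-2,6-dimethylocta-2,6-dienal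
Conditions: MnO2, CH2Cl2, rt
Reagents that add atoms: none
Why: MnO2 oxidation of a primary allylic alcohol stops at the enal and leaves alkene geometry and silyl ether untouched.

**Step 4**
Reactants: 4 enal; 5 3-hydroxy-3-methylbutan-2-one
Product: 7 (4E,6E,10E)-12-(tert-butyldimethylsilyloxy)-2-hydroxy-2,6,10-trimethyldodeca-4,6,10-trien-3-one, via aldol adduct 6 (not isolated)
Conditions: 5 (3 equiv), LiOH·H2O (0.5 equiv), THF–MeOH–H2O, 40 °C
Reagents that add atoms: none
Why: In this Claisen–Schmidt-type crossed aldol condensation 5 enolises only at its methyl group and is too hindered to self-condense, 4 has no α-hydrogen, and E1cB loss of water from 6 gives the thermodynamically preferred E-C12'=C13' alkene, the open α'-hydroxy enone being the form normally isolated from hydroxide-mediated condensations of this ketone.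

**Step 5**
Reactants: 7 α'-hydroxy dienone
Product: 9 (3S,5S)-5-[(2E,6E)-8-(tert-butyldimethylsilyloxy)-6-methylocta-2,6-dien-2-yl]-2,2-dimethyloxolan-3-ol, via racemic oxolan-3-one 8 (not isolated)
Conditions: KOt-Bu (0.5 equiv), THF–t-BuOH (4:1), 40 °C, Ar; then trans-RuCl2[(R)-xylbinap][(R)-daipen] (1 mol %), H2 (2 atm), 40 °C (xylbinap = 2,2'-bis[bis(3,5-dimethylphenyl)phosphino]-1,1'-binaphthyl, daipen = 1,1-bis(4-methoxyphenyl)-3-methylbutane-1,2-diamine)
Reagents that add atoms: none
Why: Proposed new method: KOt-Bu turns the C15' hydroxyl of 7 into its potassium alkoxide, which attacks C12' of the dienone (O–C12' bond, oxolane closed in the 5-endo-trig mode, helped by the gem-dimethyl group), and the C13' enolate of 8 can eject the same oxygen again (E1cB), so that 7 and both antipodes of 8 form one equilibrating pool from which the Ru–H/N–H complex removes ketone irreversibly by outer-sphere transfer of H2 to C14'=O. The closest known reaction types are the base-promoted dynamic kinetic resolution of stereolabile ketones with RuCl2(diphosphine)(diamine) and H2, the hydrogen-transfer resolution of 2-substituted chroman-4-ones that racemise by retro-oxa-Michael opening, and the cyclisation of α'-hydroxy enones to oxolan-3-ones. Since alkoxide 5-endo-trig closure is stereoelectronically reluctant and loses to solvent addition in alcoholic alkoxide, the usual 2-propanol is replaced by THF with t-BuOH as the only proton source (the medium in which sulfonyl-substituted homoallylic alcohols close in the same mode): the alkoxide is poorly solvated, t-BuO− is too bulky to add to C12', no transfer hydrogenation can run backwards, and closure is allowed to reach equilibrium before H2 is admitted. C14' is fixed by the catalyst, which distinguishes the quaternary C15' flank from the C13' methylene and should place hydride on the Re face, and C12' is fixed by kinetic selection, because only in (12'S)-8 is that Re face the one remote from the C12' alkenyl substituent, so this antipode is drained to the cis (12'S,14'S) alcohol while the other waits and is recycled through 7. The step needs ring opening to outrun reduction of the mismatched antipode, which low H2 pressure, low catalyst loading and 40 °C are meant to ensure, and it needs the open ketone to survive, which should follow from its acyclic tertiary-carbinol flank (a ketone type that this catalyst family reduces only sluggishly, whereas in 8 the quaternary carbon is tied back in the ring and the α-oxygen activates the carbonyl), its dienone conjugation and its small share at equilibrium. Incomplete selection at C12' would show up as the trans diastereomer, removable by chromatography, and not as a loss of enantiopurity.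

**Step 6**
Reactants: 9 oxolanol silyl ether
Product: 10 (3S,5S)-5-[(2E,6E)-8-hydroxy-6-methylocta-2,6-dien-2-yl]-2,2-dimethyloxolan-3-ol
Conditions: Bu4NF, THF, 0 °C to rt
Reagents that add atoms: none
Why: Fluoride-induced cleavage of the primary silyl ether is safe here because nothing else in 9 is sensitive to fluoride or mild base.

**Step 7**
Reactants: 10 diol
Product: 11 (2E,6E)-7-[(2S,4S)-4-hydroxy-5,5-dimethyloxolan-2-yl]-3-methylocta-2,6-dienal
Conditions: MnO2, CH2Cl2, rt
Reagents that add atoms: none
Why: MnO2 oxidises only the allylic primary alcohol, so the saturated C14' carbinol needs no protection at this stage and the 6'E geometry is kept.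

**Step 8**
Reactants: 11 hydroxy enal
Product: 12 (2E,6E)-7-[(2S,4S)-5,5-dimethyl-4-(triethylsilyloxy)oxolan-2-yl]-3-methylocta-2,6-dienal
Conditions: TESCl, imidazole, 4-(dimethylamino)pyridine (cat.), DMF, rt
Reagents that add atoms: chlorotriethylsilane CC[Si](Cl)(CC)CC
Why: Silyl ether formation at C14' uses triethylsilyl because the neopentyl-like surroundings make it robust enough for steps 9 and 14 while it still leaves under the mild fluoride of step 16.

**Step 9**
Reactants: 12 enal; 13 allenylboronic acid pinacol ester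
Product: 15 (4S,5E,9E)-10-[(2S,4S)-5,5-dimethyl-4-(triethylsilyloxy)oxolan-2-yl]-6-methylundeca-5,9-dien-1-yn-4-ol, via pinacol borate ester 14 (not isolated)
Conditions: (S)-3,3'-bis(2,4,6-triisopropylphenyl)-1,1'-binaphthyl-2,2'-diyl hydrogen phosphate (10 mol %), 4 Å MS, toluene, −20 °C; aq. NaHCO3 work-up
Reagents that add atoms: none
Why: Chiral phosphoric acid-catalysed allenylboration (SE2' propargylation through a closed six-membered transition state in which the acid hydrogen-bonds to a boronate oxygen) gives only the homopropargylic alcohol, and the (S)-acid should direct attack to the Si face of the enal and so set 5'S irrespective of the remote ring stereocentres.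

**Step 10**
Reactants: 16 2-hydroxy-3-methylbenzaldehyde
Product: 18 2,5-dihydroxy-3-methylbenzaldehyde, via potassium aryl sulfate 17 (not isolated)
Conditions: K2S2O8, aq. KOH, 0 °C to rt; then aq. HCl, 80 °C
Reagents that add atoms: potassium peroxydisulfate [K+].[K+].[O-]S(=O)(=O)OOS(=O)(=O)[O-]
Why: In the Elbs persulfate oxidation the phenoxide attacks peroxydisulfate through its only free activated position, the para carbon C5, and acid hydrolysis of sulfate 17 frees the hydroquinone, as in the conversion of salicylaldehyde into gentisaldehyde.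

**Step 11**
Reactants: 18 dihydroxy aldehyde
Product: 19 2,5-bis(tert-butyldimethylsilyloxy)-3-methylbenzaldehyde
Conditions: TBSCl, imidazole, DMF, rt to 40 °C
Reagents that add atoms: tert-butyldimethylsilyl chloride CC(C)(C)[Si](C)(C)Cl
Why: Imidazole-promoted silylation of both phenols masks the oxidation-prone hydroquinone with groups that fall together with the C14' silyl ether in the last step.

**Step 12**
Reactants: 19 bis-silyl aldehyde
Product: 20 [2,5-bis(tert-butyldimethylsilyloxy)-3-methylphenyl]methanol
Conditions: i-Bu2AlH, CH2Cl2, −78 °C; aq. potassium sodium tartrate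
Reagents that add atoms: none
Why: Hydride reduction at low temperature gives an aluminium alkoxide that is too weakly nucleophilic to trigger migration of the ortho silyl group from the phenol oxygen to the benzylic oxygen.

**Step 13**
Reactants: 20 benzylic alcohol
Product: 21 1,4-bis(tert-butyldimethylsilyloxy)-2-(chloromethyl)-6-methylbenzene
Conditions: PPh3, N-chlorosuccinimide, THF, 0 °C to rt
Reagents that add atoms: N-chlorosuccinimide O=C1CCC(=O)N1Cl
Why: Appel-type chlorination (alkoxyphosphonium salt displaced by chloride) runs under neutral conditions that spare the aryl silyl ethers.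

**Step 14**
Reactants: 15 homopropargylic alcohol; 21 benzylic chloride
Product: 23 (2E,5S,6E,10E)-1-[2,5-bis(tert-butyldimethylsilyloxy)-3-methylphenyl]-11-[(2S,4S)-5,5-dimethyl-4-(triethylsilyloxy)oxolan-2-yl]-3,7-dimethyldodeca-2,6,10-trien-5-ol, via alkenylalane 22 (not isolated)
Conditions: Me3Al (4 equiv), Cp2ZrCl2 (0.25 equiv), CH2Cl2, 0 °C to rt; volatiles removed in vacuo; then 21, NiCl2(PPh3)2 (5 mol %)/n-BuLi (10 mol %), THF, rt; aq. potassium sodium tartrate
Reagents that add atoms: trimethylaluminium C[Al](C)C
Why: Negishi carboalumination adds CH3 to C3' and aluminium to C2' in syn fashion after excess Me3Al has turned the C5' hydroxyl into its aluminium alkoxide, and cross-coupling of alkenylalane 22 with the benzylic chloride under zerovalent nickel, a reaction well known for polyprenyl–arene junctions, forms C1'–C2' with retention and so gives the 2'E alkene.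

**Step 15**
Reactants: 23 C5' alcohol
Product: 24 (2E,5S,6E,10E)-1-[2,5-bis(tert-butyldimethylsilyloxy)-3-methylphenyl]-11-[(2S,4S)-5,5-dimethyl-4-(triethylsilyloxy)oxolan-2-yl]-3,7-dimethyldodeca-2,6,10-trien-5-yl acetate
Conditions: Ac2O, pyridine, 4-(dimethylamino)pyridine (cat.), CH2Cl2, 0 °C
Reagents that add atoms: acetic anhydride CC(=O)OC(C)=O
Why: Nucleophile-catalysed acylation of the only free hydroxyl group proceeds at oxygen and therefore with retention at C5'.

**Step 16**
Reactants: 24 tris-silyl acetate
Product: 25 (2E,5S,6E,10E)-1-(2,5-dihydroxy-3-methylphenyl)-11-[(2S,4S)-4-hydroxy-5,5-dimethyloxolan-2-yl]-3,7-dimethyldodeca-2,6,10-trien-5-yl acetate (CNP0227918.2)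
Conditions: Et3N·3HF, THF, rt, Ar
Reagents that add atoms: none
Why: Mildly acidic fluoride cleaves both aryl silyl ethers and the triethylsilyl ether in one operation without generating phenoxide, so that the allylic acetate should be neither transferred nor hydrolysed and the hydroquinone stays unoxidised under argon.

**Compound list**

1 | geraniol | CC(C)=CCC/C(C)=C/CO | starting material
2 | tert-butyl{[(2E)-3,7-dimethylocta-2,6-dien-1-yl]oxy}dimethylsilane | CC(C)=CCC/C(C)=C/CO[Si](C)(C)C(C)(C)C | intermediate
3 | (2E,6E)-8-(tert-butyldimethylsilyloxy)-2,6-dimethylocta-2,6-dien-1-ol | OC/C(C)=C/CC/C(C)=C/CO[Si](C)(C)C(C)(C)C | intermediate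
4 | (2E,6E)-8-(tert-butyldimethylsilyloxy)-2,6-dimethylocta-2,6-dienal | O=C/C(C)=C/CC/C(C)=C/CO[Si](C)(C)C(C)(C)C | intermediate
5 | 3-hydroxy-3-methylbutan-2-one | CC(=O)C(C)(C)O | starting material
6 | (6E,10E)-12-(tert-butyldimethylsilyloxy)-2,5-dihydroxy-2,6,10-trimethyldodeca-6,10-dien-3-one, racemic | CC(C)(O)C(=O)CC(O)/C(C)=C/CC/C(C)=C/CO[Si](C)(C)C(C)(C)C | intermediate
7 | (4E,6E,10E)-12-(tert-butyldimethylsilyloxy)-2-hydroxy-2,6,10-trimethyldodeca-4,6,10-trien-3-one | CC(C)(O)C(=O)/C=C/C(C)=C/CC/C(C)=C/CO[Si](C)(C)C(C)(C)C | intermediate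
8 | 5-[(2E,6E)-8-(tert-butyldimethylsilyloxy)-6-methylocta-2,6-dien-2-yl]-2,2-dimethyloxolan-3-one, racemic | CC(C)(C)[Si](C)(C)OC/C=C(\C)CC/C=C(\C)C1CC(=O)C(C)(C)O1 | intermediate
9 | (3S,5S)-5-[(2E,6E)-8-(tert-butyldimethylsilyloxy)-6-methylocta-2,6-dien-2-yl]-2,2-dimethyloxolan-3-ol | CC(C)(C)[Si](C)(C)OC/C=C(\C)CC/C=C(\C)[C@@H]1C[C@H](O)C(C)(C)O1 | intermediate
10 | (3S,5S)-5-[(2E,6E)-8-hydroxy-6-methylocta-2,6-dien-2-yl]-2,2-dimethyloxolan-3-ol | OC/C=C(\C)CC/C=C(\C)[C@@H]1C[C@H](O)C(C)(C)O1 | intermediate
11 | (2E,6E)-7-[(2S,4S)-4-hydroxy-5,5-dimethyloxolan-2-yl]-3-methylocta-2,6-dienal | O=C/C=C(\C)CC/C=C(\C)[C@@H]1C[C@H](O)C(C)(C)O1 | intermediate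
12 | (2E,6E)-7-[(2S,4S)-5,5-dimethyl-4-(triethylsilyloxy)oxolan-2-yl]-3-methylocta-2,6-dienal | O=C/C=C(\C)CC/C=C(\C)[C@@H]1C[C@H](O[Si](CC)(CC)CC)C(C)(C)O1 | intermediate
13 | allenylboronic acid pinacol ester | C=C=CB1OC(C)(C)C(C)(C)O1 | starting material
14 | 2-{[(4S,5E,9E)-10-[(2S,4S)-5,5-dimethyl-4-(triethylsilyloxy)oxolan-2-yl]-6-methylundeca-5,9-dien-1-yn-4-yl]oxy}-4,4,5,5-tetramethyl-1,3,2-dioxaborolane | CC1(C)OB(O[C@H](/C=C(\C)CC/C=C(\C)[C@@H]2C[C@H](O[Si](CC)(CC)CC)C(C)(C)O2)CC#C)OC1(C)C | intermediate
15 | (4S,5E,9E)-10-[(2S,4S)-5,5-dimethyl-4-(triethylsilyloxy)oxolan-2-yl]-6-methylundeca-5,9-dien-1-yn-4-ol | O[C@H](/C=C(\C)CC/C=C(\C)[C@@H]1C[C@H](O[Si](CC)(CC)CC)C(C)(C)O1)CC#C | intermediate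
16 | 2-hydroxy-3-methylbenzaldehyde | Cc1cccc(C=O)c1O | starting material
17 | potassium 3-formyl-4-hydroxy-5-methylphenyl sulfate | Cc1cc(OS(=O)(=O)[O-])cc(C=O)c1O.[K+] | intermediate
18 | 2,5-dihydroxy-3-methylbenzaldehyde | Cc1cc(O)cc(C=O)c1O | intermediate
19 | 2,5-bis(tert-butyldimethylsilyloxy)-3-methylbenzaldehyde | Cc1cc(O[Si](C)(C)C(C)(C)C)cc(C=O)c1O[Si](C)(C)C(C)(C)C | intermediate
20 | [2,5-bis(tert-butyldimethylsilyloxy)-3-methylphenyl]methanol | Cc1cc(O[Si](C)(C)C(C)(C)C)cc(CO)c1O[Si](C)(C)C(C)(C)C | intermediate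
21 | 1,4-bis(tert-butyldimethylsilyloxy)-2-(chloromethyl)-6-methylbenzene | Cc1cc(O[Si](C)(C)C(C)(C)C)cc(CCl)c1O[Si](C)(C)C(C)(C)C | intermediate
22 | dimethylaluminium alkoxide of (1E,4S,5E,9E)-1-(dimethylalumanyl)-10-[(2S,4S)-5,5-dimethyl-4-(triethylsilyloxy)oxolan-2-yl]-2,6-dimethylundeca-1,5,9-trien-4-ol | C[Al](C)O[C@H](/C=C(\C)CC/C=C(\C)[C@@H]1C[C@H](O[Si](CC)(CC)CC)C(C)(C)O1)C/C(C)=C/[Al](C)C | intermediate
23 | (2E,5S,6E,10E)-1-[2,5-bis(tert-butyldimethylsilyloxy)-3-methylphenyl]-11-[(2S,4S)-5,5-dimethyl-4-(triethylsilyloxy)oxolan-2-yl]-3,7-dimethyldodeca-2,6,10-trien-5-ol | O[C@H](/C=C(\C)CC/C=C(\C)[C@@H]1C[C@H](O[Si](CC)(CC)CC)C(C)(C)O1)C/C(C)=C/Cc1cc(O[Si](C)(C)C(C)(C)C)cc(C)c1O[Si](C)(C)C(C)(C)C | intermediate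
24 | (2E,5S,6E,10E)-1-[2,5-bis(tert-butyldimethylsilyloxy)-3-methylphenyl]-11-[(2S,4S)-5,5-dimethyl-4-(triethylsilyloxy)oxolan-2-yl]-3,7-dimethyldodeca-2,6,10-trien-5-yl acetate | CC(=O)O[C@H](/C=C(\C)CC/C=C(\C)[C@@H]1C[C@H](O[Si](CC)(CC)CC)C(C)(C)O1)C/C(C)=C/Cc1cc(O[Si](C)(C)C(C)(C)C)cc(C)c1O[Si](C)(C)C(C)(C)C | intermediate
25 | (2E,5S,6E,10E)-1-(2,5-dihydroxy-3-methylphenyl)-11-[(2S,4S)-4-hydroxy-5,5-dimethyloxolan-2-yl]-3,7-dimethyldodeca-2,6,10-trien-5-yl acetate | CC(=O)O[C@H](/C=C(\C)CC/C=C(\C)[C@@H]1C[C@H](O)C(C)(C)O1)C/C(C)=C/Cc1cc(O)cc(C)c1O | target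

**Step count**

Total step count: 16.
Longest linear sequence: 12 steps (steps 1–9, then 14–16). The arene fragment (steps 10–13) is made in parallel.

**Steps most likely to fail**

**Step 5.**
- Ring opening of 8 may be too slow to keep the resolution dynamic.
- The open dienone may be hydrogenated.
- The catalyst may discriminate poorly between the two antipodes of 8.
- The 10'E alkene may drift through the extended enolate of 7.

The fallback runs from 7 back to 9 and separates the two events into known reactions. Dienone 7 is closed with catalytic p-toluenesulfonic acid in 1,2-dichloroethane at 60 °C. This is the established acid mode, in which the O-protonated enone is a hydroxyallyl cation free to rotate about C12'–C13'. Racemic 8 is isolated. It is then reduced by the Corey–Bakshi–Shibata method with (R)-2-methyl-CBS-oxazaborolidine [(R)-tetrahydro-1-methyl-3,3-diphenyl-1H,3H-pyrrolo[1,2-c][1,3,2]oxazaborole] and catecholborane in toluene at −78 °C. This borane leaves trisubstituted alkenes alone. Both antipodes should be reduced from the Re face, giving 9 from (12'S)-8 and, from (12'R)-8, the trans diastereomer (3S,5R)-5-[(2E,6E)-8-(tert-butyldimethylsilyloxy)-6-methylocta-2,6-dien-2-yl]-2,2-dimethyloxolan-3-ol F1. Chromatography separates the two, and 9 re-enters at step 6 at the cost of half of the material.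

**Step 14.**
- Transmetalation of the internally chelated alkoxy-alane may be sluggish.
- Residual Me3Al may transfer methyl to the benzylic chloride.
- The Lewis acid may ionise the allylic C–O bonds.

The fallback runs from 15 and 21 back to 23 and reverses the polarity of the junction. The same carboalumination is run on 15, but alane 22 is quenched with I2 in THF at −30 °C. This gives the vinyl iodide (1E,4S,5E,9E)-10-[(2S,4S)-5,5-dimethyl-4-(triethylsilyloxy)oxolan-2-yl]-1-iodo-2,6-dimethylundeca-1,5,9-trien-4-ol F2, which is purified. Chloride 21 is treated with zinc dust and LiCl in THF to give [2,5-bis(tert-butyldimethylsilyloxy)-3-methylbenzyl]zinc chloride F3. Negishi coupling of F2 with F3 follows, with Pd(OAc)2 and 2-dicyclohexylphosphino-2',6'-dimethoxybiphenyl in THF at rt. This catalyst system tolerates free hydroxyl groups and should give 23 with retention of the 2'E geometry.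

**Step 9.**
- Facial selectivity may be insufficient with a β,β-disubstituted enal.

The fallback runs from 12 back to 15 and replaces asymmetric addition by resolution. Barbier addition of propargyl bromide with zinc dust in THF/aq. NH4Cl gives (5E,9E)-10-[(2S,4S)-5,5-dimethyl-4-(triethylsilyloxy)oxolan-2-yl]-6-methylundeca-5,9-dien-1-yn-4-ol as a mixture of both C5' epimers F4. Sharpless kinetic resolution is then run with Ti(Oi-Pr)4, D-(−)-diisopropyl tartrate and t-BuOOH (0.6 equiv) over 4 Å MS in CH2Cl2 at −20 °C. It should consume the (5'R) epimer as the epoxy alcohol (1R)-1-[(2S,3S)-3-{(3E)-4-[(2S,4S)-5,5-dimethyl-4-(triethylsilyloxy)oxolan-2-yl]pent-3-en-1-yl}-3-methyloxiran-2-yl]but-3-yn-1-ol F5. The (5'S) epimer 15 remains and is separated by chromatography.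

**Further compounds**

F1 | step 5 | (3S,5R)-5-[(2E,6E)-8-(tert-butyldimethylsilyloxy)-6-methylocta-2,6-dien-2-yl]-2,2-dimethyloxolan-3-ol | CC(C)(C)[Si](C)(C)OC/C=C(\C)CC/C=C(\C)[C@H]1C[C@H](O)C(C)(C)O1
F2 | step 14 | (1E,4S,5E,9E)-10-[(2S,4S)-5,5-dimethyl-4-(triethylsilyloxy)oxolan-2-yl]-1-iodo-2,6-dimethylundeca-1,5,9-trien-4-ol | O[C@H](/C=C(\C)CC/C=C(\C)[C@@H]1C[C@H](O[Si](CC)(CC)CC)C(C)(C)O1)C/C(C)=C/I
F3 | step 14 | [2,5-bis(tert-butyldimethylsilyloxy)-3-methylbenzyl]zinc chloride | Cc1cc(O[Si](C)(C)C(C)(C)C)cc(C[Zn]Cl)c1O[Si](C)(C)C(C)(C)C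
F4 | step 9 | (5E,9E)-10-[(2S,4S)-5,5-dimethyl-4-(triethylsilyloxy)oxolan-2-yl]-6-methylundeca-5,9-dien-1-yn-4-ol, both C5' epimers | OC(/C=C(\C)CC/C=C(\C)[C@@H]1C[C@H](O[Si](CC)(CC)CC)C(C)(C)O1)CC#C
F5 | step 9 | (1R)-1-[(2S,3S)-3-{(3E)-4-[(2S,4S)-5,5-dimethyl-4-(triethylsilyloxy)oxolan-2-yl]pent-3-en-1-yl}-3-methyloxiran-2-yl]but-3-yn-1-ol | O[C@H](CC#C)[C@@H]1O[C@@]1(C)CC/C=C(\C)[C@@H]2C[C@H](O[Si](CC)(CC)CC)C(C)(C)O2
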